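The runs come from a simulation for an exercise.

| flask | substrate | free enzyme | added ligand | temperature | remark | time |
|---|---|---|---|---|---|---|
| south-west | 0.20 M (fed, over 80 min) | 3.2 µM | 7.4 µM | 20 °C | run made earlier; the fed solution adds 0.25 times the starting volume |  |
| summer | 0.20 M | 0.80 µM | 11 µM | 20 °C | everything together at the start, the whole solution of substrate included, so that from the start the volume is larger by 0.25 times the starting volume | 80 min |
| noon | 0.20 M (fed, over 80 min) | 3.2 µM | 11 µM | 20 °C | the fed solution adds 0.25 times the starting volume | 80 min |

- south-west (time / min: product / %, substrate / %): 0.833: 0.4, 1.5; 2.50: 0.4, 3.3; 5.00: 1.0, 5.9; 6.00: 1.0, 7.3; 10.0: 3.0, 9.2; 12.0: 3.4, 10.1; 15.0: 5.6, 12.5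

(scatter of a reading: 0.5 percentage points)

- every charge counts on the volume at the start, and the solution that is fed holds the whole dose
- percentages count the whole charge, also what has not yet gone in
- no earlier run changes the charge of free enzyme; that part of a forecast is a guess
- no earlier run changes the charge of added ligand; that part of a forecast is a guess

* which one finishes higher in amount of product, in percent of the substrate charged ("neither" within 2 percentage points) (summer / noon / neither)
* amount of product at the end, in percent of the substrate charged, summer
* amount of product at the end, in percent of the substrate charged, noon

The south-west run supplies the reckoning for both flasks. Free enzyme is its smallest charge, yet by 15.0 min that run holds 11.2 mM of product per starting volume, so free enzyme turns over, and the substrate balance is feed in minus removal. In the south-west run, the product gained from 6.00 min to 15.0 min, divided by that time and by the mean substrate, reads as a removal constant of 0.0516 min⁻¹. Divided by the free enzyme charged, this gives 0.0161 µM⁻¹ min⁻¹, the clearance, meaning the pseudo-first-order removal constant per unit of free enzyme. It is a reading with scatter, taken at one charge of added ligand.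

Noon's free enzyme, thinned to the full volume, gives a removal constant of 0.0413 min⁻¹, so its dosing time holds a dose number N of 3.30 time constants. A steady feed against such removal leaves one minus e to the minus N, divided by N, as substrate. For noon that is 29.2 %, which puts product at 70.8 %. Summer has a quarter of that enzyme at the same volume, so its constant is 0.01033 min⁻¹, lower than noon's, and plain decay over 80 min puts summer's product at 56.2 %. This reckoning commits to noon. Its weak link is summer, which starts at 0.160 M, far above the 0.0250 M per starting volume in the last reading of the south-west run.

The forecast also names noon, but it stands lower on both flasks, at 42 % for summer and 65 % for noon, and it warns of “Saturation at high substrate, untested because the run stayed below 0.03 M”.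

The higher flask is noon, with summer at 36.3 % and noon at 66.9 %.

    substrate + free enzyme → product + free enzyme, rate k1*[substrate]*[free enzyme]/(1 + ([substrate]/Km1)) (0.116 M, k = 468 M⁻¹ s⁻¹, Ea = 38.0 kJ mol⁻¹)
    free enzyme + added ligand ⇌ idle complex, settled at all times (K = 59100 M⁻¹, ΔH = −36.0 kJ mol⁻¹)
    free enzyme → unfolded enzyme (k = 8.62 × 10⁻⁷ s⁻¹, Ea = 264 kJ mol⁻¹)
    (constants at 20 °C)

Summer holds 63.7 % of its substrate at 80.0 min. Reforged on that amount, summer's clearance is 0.008817 µM⁻¹ min⁻¹, which is 0.548 of the carried value. Carried unchanged to a neighbour flask, noon's recipe with 1.90 µM of free enzyme, the clearance gives N of 1.96 and 43.8 % substrate left, while that flask holds 51.7 % at 80.0 min.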